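I had no constant of any step, so I read what I could from the south run, which took twice the substrate of this flask.

| flask | substrate | gas | remark | time |
|---|---|---|---|---|
| south | 80 mM (in portions, 3) | 2.4 mM (held) | run made earlier; portions every 15 min |  |
| flask | 40 mM (in portions, 3) | 2.4 mM (held) | the portions of substrate follow each other after 15 min, the first at the start | 40 h |

south run (percent of the substrate charged)

| time / h | substrate / % | target / % |
|---|---|---|
| 1.33 | 0 | 47 |
| 2.50 | 2 | 11 |
| 4.00 | 1 | 7 |
| 5.00 | 0 | 7 |
| 6.00 | 1 | 10 |
| 8.00 | 2 | 7 |

(scatter of a reading: 2 percentage points)

- at the start none of coupling partner is dissolved
- steps thought possible: substrate + coupling partner + released group -> target + 2 released group; substrate + coupling partner -> target + released group; target <-> isomer of the product; gas <-> coupling partner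
- the reaction counts as stopped when no species that holds the substrate changes by six tenths of a point or more over the second half of the time
- a reading of target is of its free form alone

* which holds at 40 h: what has brought the reaction to rest, or that it has not come to rest (forward and back rates have come level / it is still moving / all of the substrate has reacted)
* part of the substrate gone at 40 h
* the target standing at 40 h, as a percentage of the substrate charged

In the south run, target read 47% at 1.33 h and lay low from 4.00 h on. From 4.00 h on, target was the small share in the south run, so I reckoned target and took the isomer, which was not read, as the remainder. The mean of the last 4 target readings, 7.75%, I called s, the resting share of target: the part of the substrate charged that stands as target once target and isomer have levelled, which is thermodynamic control. Its scatter was 1 percentage point.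

But was that a rest or a slow fall? Between 1.33 h and 2.50 h the excess of target over s shrank from 39 points to 3.2 points, which gave a half-life of about 0.326 h. That is rough, since the smaller excess is barely above the scatter, yet 40 h is far longer than this.

Next doubt: the charge was halved. Target and isomer pass one into the other, one for one, so I took s as a share that does not follow the charge and carried it over. Released group stands on both sides of one coupling step, however, and with less substrate the coupling could slow. Stretching 1.33 h, when the south substrate read 0%, by the ratio of charges gave an estimate of 2.66 h, still much shorter than 40 h. I therefore committed to s for target and to full conversion at 40 h. Which of two rests the question would name, the substrate ending or target and isomer levelling, I could not read from this run.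

The forecast gave 100% conversion and 8% of target, and its answer for the end was this: forward and back rates have come level. It held that “rest comes from forward and back rates levelling”.

This flask gave 7.69% of target at 40 h, with 100% conversion, and the answer for the end was this: all of the substrate has reacted. Of the substrate charged, 0% was left, and the largest change of any share over the second half of the time was 0 points.

    substrate + coupling partner + released group → target + 2 released group (k = 1300 M⁻² min⁻¹)
    substrate + coupling partner → target + released group (k = 0.0120 M⁻¹ min⁻¹)
    target ⇌ isomer of the product (K = 12.0, k = 0.0320 min⁻¹)
    gas ⇌ coupling partner, rate k4*(csat - [coupling partner]) (kL = 12.0 min⁻¹)

This flask's target lay 0.060 points from the reading s, less than the scatter of s. For a further flask, like this one but charged with 10 mM of substrate, s gives 0.775 mM of target, and at 40.0 h that flask stood at 7.69% of its substrate charged, or 0.769 mM.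

The runs are simulated with made-up constants, and the scatter is random.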